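## Retrosynthetic overview

1. Ring B (pyran, O2–C1 and C3=C4) closes last, by the C1 hydroxyl adding to a C3 ketone. That ketone and the acrylic acid are carried through the route as a 2‑furyl group.
2. The C6 ester comes from anti opening, at C6, of a C6–C7 epoxy ketone by the protected aryl carboxylic acid. The C4a=C8a double bond comes from a decarboxylative dehydrogenation that removes an allyl ester at C8a, after C1 has been added there with formaldehyde.
3. Ring A (C4a, C5, C6, C7, C8, C8a) is made first, in one operation, from an enal (C4a–C5–C6, furfuryl on C4a) and a γ‑chloro β‑keto ester (C7–C8–C8a): Michael addition C8a→C4a, aldol C7→C6, epoxide closure.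
4. Enabling feature: the C8 ketone is flanked by C7 and C8a, a 1,3‑dinucleophile once C8a bears an ester. C4a and C6 stand 1,3 like the β‑carbon and carbonyl carbon of an enal. The trans C6‑acyloxy/C7‑hydroxy pair beside C8=O is an opened 2‑methyl‑2,3‑epoxy ketone. C4a is trigonal in the target, so the centre the catalyst sets there is only a relay.
5. Order of rings: ring A with its oxirane (step 4), then ring B (step 14).

Key step: step 4

Remark: atom numbers C1–C8a are those of the 1H‑isochromene core of the target and are used for all intermediates; ring A is the carbocycle, ring B the pyran.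
Remark: 2‑chloropropanoyl chloride is used as the racemate, because its centre is enolised in step 4. Compounds 13 and 14 are drawn as the expected major epimer at the ester‑bearing carbon, a centre that step 7 removes.

## Route

Step 1
Reactants: 1 furan
Product: 3 2-allylfuran, via furan-2-yllithium 2 (not isolated)
Conditions: n-BuLi, THF, −78 → 0 °C; allyl bromide, −78 °C → rt
Reagents that add atoms: allyl bromide, C=CCBr
Why: α‑lithiation of furan followed by alkylation of the aryllithium with an allylic bromide is a standard way to 2‑alkylfurans.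

Step 2
Reactants: 3 2-allylfuran; 4 (E)-but-2-enal
Product: 5 (2E)-4-(furan-2-yl)but-2-enal
Conditions: second-generation Hoveyda–Grubbs catalyst (3 mol%), excess 4, CH2Cl2, 40 °C
Reagents that add atoms: none
Why: olefin cross‑metathesis of a terminal allyl arene with an excess of an enal should give the E enal under thermodynamic control, with propene lost.

Step 3
Reactants: 6 Meldrum's acid; 7 2-chloropropanoyl chloride
Product: 9 allyl 4-chloro-3-oxopentanoate, via acyl Meldrum's acid 8 (not isolated)
Conditions: pyridine, CH2Cl2, 0 °C → rt; then allyl alcohol, toluene, 90 °C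
Reagents that add atoms: allyl alcohol, C=CCO
Why: C‑acylation of Meldrum's acid and thermal alcoholysis with loss of acetone and CO2 is the standard route to β‑keto esters, here to a γ‑chloro one.

Step 4
Reactants: 5 (2E)-4-(furan-2-yl)but-2-enal; 9 allyl 4-chloro-3-oxopentanoate
Product: 12 allyl (1S,3R,4R,6S)-4-(furan-2-ylmethyl)-1-methyl-2-oxo-7-oxabicyclo[4.1.0]heptane-3-carboxylate, via Michael adduct 10 (not isolated), via chlorohydrin 11 (not isolated)
Conditions: (R)-2-[diphenyl(trimethylsilyloxy)methyl]pyrrolidine (10 mol%), PhCO2H (10 mol%), CH2Cl2, rt; then K2CO3, DMF, rt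
Reagents that add atoms: none
Why: The amine condenses with enal 5 to an E iminium ion and the doubly activated C8a–H carbon of 9 adds to C4a (Michael addition) to give 10 after hydrolysis, the enolised α‑chloro ketone carbon C7 then adds to the C6 aldehyde (aldol) to give chlorohydrin 11, and K2CO3 lets the C6 alkoxide displace chloride at C7 (intramolecular Darzens closure) to give 12. The closest known reaction type is the prolinol‑silyl‑ether‑catalysed domino Michael/aldol/intramolecular SN2 reaction of γ‑chloro β‑keto esters with enals to epoxycyclohexanones, used here with a γ‑methyl group on the keto ester. Ring A closes by a 6‑(enolendo)‑exo‑trig aldol addition and the oxirane by a 3‑exo‑tet substitution. C4a is set by the catalyst, whose diphenyl(silyloxy)methyl group shields one face of the iminium ion; C6 and C7 follow from C4a, because in the chair‑like aldol transition state the furfuryl group is equatorial and only the chlorohydrin with axial C6–O antiperiplanar to axial C7–Cl can close, which should place the epoxide oxygen trans to the furfuryl group and give the (1S,6S) oxirane, while the ester‑bearing C8a settles trans by enolisation. The step needs conjugate addition at C4a rather than carbonyl addition (secured by iminium activation and the soft β‑keto ester), aldol attack from C7 rather than C8a (only C7 forms a six‑membered ring) and epoxide closure ahead of other chloride loss (secured by the reversible aldol, which funnels material through the antiperiplanar chlorohydrin). C4a and C8a are relay centres that step 7 removes, so the step delivers both C–C bonds of ring A and the two lasting stereocentres in one operation.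

Step 5
Reactants: 12 epoxy β-keto ester
Product: 13 allyl (1S,3R,4R,6S)-4-(furan-2-ylmethyl)-3-(hydroxymethyl)-1-methyl-2-oxo-7-oxabicyclo[4.1.0]heptane-3-carboxylate
Conditions: aq. CH2O (37%), KHCO3 (cat.), THF, rt
Reagents that add atoms: formaldehyde, C=O
Why: aldol hydroxymethylation of the β‑keto ester at its only acidic C–H (C8a) installs C1; attack anti to the neighbouring furfuryl group should give the epimer shown, and the configuration is of no consequence because step 7 makes C8a trigonal.

Step 6
Reactants: 13 hydroxymethyl keto ester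
Product: 14 allyl (1S,3R,4R,6S)-3-({[tert-butyl(dimethyl)silyl]oxy}methyl)-4-(furan-2-ylmethyl)-1-methyl-2-oxo-7-oxabicyclo[4.1.0]heptane-3-carboxylate
Conditions: TBSCl, imidazole, DMF, 0 °C → rt
Reagents that add atoms: tert-butyl(chloro)dimethylsilane, CC(C)(C)[Si](C)(C)Cl
Why: silylation of the primary alcohol blocks retro‑aldol loss of formaldehyde and β‑hydroxide loss in the next step.

Step 7
Reactants: 14 silyl ether allyl ester
Product: 15 (1S,6S)-3-({[tert-butyl(dimethyl)silyl]oxy}methyl)-4-(furan-2-ylmethyl)-1-methyl-7-oxabicyclo[4.1.0]hept-3-en-2-one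
Conditions: Pd(OAc)2 (5 mol%), dppe (5 mol%), MeCN, 80 °C
Reagents that add atoms: none
Why: Tsuji decarboxylation–dehydrogenation: zerovalent palladium ionises the allyl ester, loss of CO2 gives a palladium enolate, and β‑hydride elimination of the C4a hydrogen should give the tetrasubstituted C4a=C8a enone with propene as co‑product; the activating ester and both relay centres disappear, and the oxirane centres are not touched.

Step 8
Reactants: 16 2,3,4-trimethoxy-6-methylbenzaldehyde
Product: 17 2,3,4-trihydroxy-6-methylbenzaldehyde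
Conditions: BBr3, CH2Cl2, −78 °C → rt; H2O
Reagents that add atoms: none
Why: exhaustive cleavage of aryl methyl ethers with BBr3, which the aldehyde tolerates.

Step 9
Reactants: 17 2,3,4-trihydroxy-6-methylbenzaldehyde
Product: 18 4-hydroxy-2,2,6-trimethyl-1,3-benzodioxole-5-carbaldehyde
Conditions: 2,2-dimethoxypropane, TsOH (cat.), toluene, 80 °C
Reagents that add atoms: 2,2-dimethoxypropane, COC(C)(C)OC
Why: acid‑catalysed ketalisation should take the 3,4‑diol, because the 2‑hydroxyl is tied up in a hydrogen bond to the aldehyde.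

Step 10
Reactants: 18 hydroxy acetonide aldehyde
Product: 19 4-methoxy-2,2,6-trimethyl-1,3-benzodioxole-5-carbaldehyde
Conditions: MeI, K2CO3, DMF, rt
Reagents that add atoms: iodomethane, CI
Why: Williamson methylation of the one remaining phenol.

Step 11
Reactants: 19 methoxy acetonide aldehyde
Product: 20 4-methoxy-2,2,6-trimethyl-1,3-benzodioxole-5-carboxylic acid
Conditions: NaClO2, NaH2PO4, 2-methyl-2-butene, t-BuOH/H2O, 0 °C → rt
Reagents that add atoms: sodium chlorite, [Na+].[O-]Cl=O
Why: Pinnick oxidation of the aldehyde; the alkene scavenger protects the electron‑rich ring from hypochlorous acid.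

Step 12
Reactants: 15 epoxy enone; 20 protected aryl acid
Product: 21 (1R,6S)-4-({[tert-butyl(dimethyl)silyl]oxy}methyl)-3-(furan-2-ylmethyl)-6-hydroxy-6-methyl-5-oxocyclohex-3-en-1-yl 4-methoxy-2,2,6-trimethyl-1,3-benzodioxole-5-carboxylate
Conditions: 20 (excess), Cs2CO3 (0.2 equiv), DMF, 60 °C
Reagents that add atoms: none
Why: SN2 opening of the oxirane by the caesium carboxylate at C6, the less substituted carbon and the one not alpha to the ketone, with inversion should give the trans C6‑acyloxy/C7‑hydroxy pair; this sets (R) at C6 and keeps (S) at C7, and the carboxylate is too weak a base to remove a C5 proton.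

Step 13
Reactants: 21 furyl hydroxy ester
Product: 25 (2E)-4-oxopent-2-enoic acid 25 carrying ring A at C5, via endoperoxide 22 (not isolated), via cis keto enal 23 (not isolated), via trans keto enal 24 (not isolated)
Conditions: O2, visible light, tetraphenylporphyrin (cat.), CH2Cl2, −78 °C; Me2S, −78 °C → rt; pyridine (cat.), rt; then NaClO2, NaH2PO4, 2-methyl-2-butene, t-BuOH/H2O, 0 °C
Reagents that add atoms: dioxygen, O=O; sodium chlorite, [Na+].[O-]Cl=O
Why: the 2‑alkylfuran is a masked 4‑oxobut‑2‑enoic acid: [4+2] cycloaddition of singlet oxygen, reduction of the endoperoxide by the sulfide, base‑catalysed cis‑to‑trans isomerisation and Pinnick oxidation are all known on 2‑alkylfurans, and the electron‑poor enone and the benzoate ring should not compete.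

Step 14
Reactants: 25 keto acid
Product: 28 (2E)-3-[(6R,7S)-6-(3,4-dihydroxy-2-methoxy-6-methylbenzoyl)oxy-7-hydroxy-7-methyl-8-oxo-5,6,7,8-tetrahydro-1H-isochromen-3-yl]prop-2-enoic acid, via desilylated keto acid 26 (not isolated), via acetonide-protected pyran acid 27 (not isolated)
Conditions: TFA/H2O (9:1), CH2Cl2, 0 °C → rt
Reagents that add atoms: none
Why: aqueous acid cleaves the primary silyl ether, the freed C1 hydroxyl adds to the C3 ketone and water is lost toward C4 to give the cyclic dienol ether of ring B (a six‑membered ring, driven by conjugation with the C4a=C8a–C8 enone and the acrylic acid), and the same medium hydrolyses the catechol acetonide; both are standard acid‑mediated operations.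

## Compound list

1 | furan | c1ccoc1 | starting material
2 | furan-2-yllithium | [Li]c1ccco1 | intermediate
3 | 2-allylfuran | C=CCc1ccco1 | intermediate
4 | (E)-but-2-enal (crotonaldehyde) | C/C=C/C=O | starting material
5 | (2E)-4-(furan-2-yl)but-2-enal | O=C/C=C/Cc1ccco1 | intermediate
6 | 2,2-dimethyl-1,3-dioxane-4,6-dione (Meldrum's acid) | CC1(C)OC(=O)CC(=O)O1 | starting material
7 | 2-chloropropanoyl chloride (racemic) | CC(Cl)C(Cl)=O | starting material
8 | 5-(2-chloro-1-hydroxypropylidene)-2,2-dimethyl-1,3-dioxane-4,6-dione (racemic) | CC(Cl)C(O)=C1C(=O)OC(C)(C)OC1=O | intermediate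
9 | allyl 4-chloro-3-oxopentanoate (racemic) | CC(Cl)C(=O)CC(=O)OCC=C | intermediate
10 | allyl 4-chloro-2-[(2S)-1-(furan-2-yl)-4-oxobutan-2-yl]-3-oxopentanoate (epimers at the two enolisable carbons) | C=CCOC(=O)C(C(=O)C(C)Cl)[C@@H](Cc1ccco1)CC=O | intermediate
11 | allyl (1R,3R,4S,6R)-3-chloro-6-(furan-2-ylmethyl)-4-hydroxy-3-methyl-2-oxocyclohexane-1-carboxylate | C=CCOC(=O)[C@@H]1[C@@H](Cc2ccco2)C[C@H](O)[C@@](C)(Cl)C1=O | intermediate
12 | allyl (1S,3R,4R,6S)-4-(furan-2-ylmethyl)-1-methyl-2-oxo-7-oxabicyclo[4.1.0]heptane-3-carboxylate | C=CCOC(=O)[C@@H]1[C@@H](Cc2ccco2)C[C@@H]3O[C@]3(C)C1=O | intermediate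
13 | allyl (1S,3R,4R,6S)-4-(furan-2-ylmethyl)-3-(hydroxymethyl)-1-methyl-2-oxo-7-oxabicyclo[4.1.0]heptane-3-carboxylate | C=CCOC(=O)[C@@]1(CO)[C@@H](Cc2ccco2)C[C@@H]3O[C@]3(C)C1=O | intermediate
14 | allyl (1S,3R,4R,6S)-3-({[tert-butyl(dimethyl)silyl]oxy}methyl)-4-(furan-2-ylmethyl)-1-methyl-2-oxo-7-oxabicyclo[4.1.0]heptane-3-carboxylate | C=CCOC(=O)[C@@]1(CO[Si](C)(C)C(C)(C)C)[C@@H](Cc2ccco2)C[C@@H]3O[C@]3(C)C1=O | intermediate
15 | (1S,6S)-3-({[tert-butyl(dimethyl)silyl]oxy}methyl)-4-(furan-2-ylmethyl)-1-methyl-7-oxabicyclo[4.1.0]hept-3-en-2-one | CC(C)(C)[Si](C)(C)OCC1=C(Cc2ccco2)C[C@@H]3O[C@]3(C)C1=O | intermediate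
16 | 2,3,4-trimethoxy-6-methylbenzaldehyde | COc1cc(C)c(C=O)c(OC)c1OC | starting material
17 | 2,3,4-trihydroxy-6-methylbenzaldehyde | Cc1cc(O)c(O)c(O)c1C=O | intermediate
18 | 4-hydroxy-2,2,6-trimethyl-1,3-benzodioxole-5-carbaldehyde | Cc1cc2OC(C)(C)Oc2c(O)c1C=O | intermediate
19 | 4-methoxy-2,2,6-trimethyl-1,3-benzodioxole-5-carbaldehyde | COc1c(C=O)c(C)cc2OC(C)(C)Oc12 | intermediate
20 | 4-methoxy-2,2,6-trimethyl-1,3-benzodioxole-5-carboxylic acid | COc1c(C(=O)O)c(C)cc2OC(C)(C)Oc12 | intermediate
21 | (1R,6S)-4-({[tert-butyl(dimethyl)silyl]oxy}methyl)-3-(furan-2-ylmethyl)-6-hydroxy-6-methyl-5-oxocyclohex-3-en-1-yl 4-methoxy-2,2,6-trimethyl-1,3-benzodioxole-5-carboxylate | COc1c(C(=O)O[C@@H]2CC(Cc3ccco3)=C(CO[Si](C)(C)C(C)(C)C)C(=O)[C@@]2(C)O)c(C)cc4OC(C)(C)Oc14 | intermediate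
22 | furan endoperoxide of 21 (2,3,7-trioxabicyclo[2.2.1]hept-5-en-1-ylmethyl in place of furan-2-ylmethyl; mixture at the new bridgeheads) | COc1c(C(=O)O[C@@H]2CC(CC35C=CC(OO3)O5)=C(CO[Si](C)(C)C(C)(C)C)C(=O)[C@@]2(C)O)c(C)cc4OC(C)(C)Oc14 | intermediate
23 | (1R,6S)-4-({[tert-butyl(dimethyl)silyl]oxy}methyl)-3-[(3Z)-2,5-dioxopent-3-en-1-yl]-6-hydroxy-6-methyl-5-oxocyclohex-3-en-1-yl 4-methoxy-2,2,6-trimethyl-1,3-benzodioxole-5-carboxylate | COc1c(C(=O)O[C@@H]2CC(CC(=O)/C=C\C=O)=C(CO[Si](C)(C)C(C)(C)C)C(=O)[C@@]2(C)O)c(C)cc4OC(C)(C)Oc14 | intermediate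
24 | (3E) isomer of 23 | COc1c(C(=O)O[C@@H]2CC(CC(=O)/C=C/C=O)=C(CO[Si](C)(C)C(C)(C)C)C(=O)[C@@]2(C)O)c(C)cc4OC(C)(C)Oc14 | intermediate
25 | (2E)-5-[(4S,5R)-2-({[tert-butyl(dimethyl)silyl]oxy}methyl)-4-hydroxy-5-[(4-methoxy-2,2,6-trimethyl-1,3-benzodioxole-5-carbonyl)oxy]-4-methyl-3-oxocyclohex-1-en-1-yl]-4-oxopent-2-enoic acid | COc1c(C(=O)O[C@@H]2CC(CC(=O)/C=C/C(=O)O)=C(CO[Si](C)(C)C(C)(C)C)C(=O)[C@@]2(C)O)c(C)cc4OC(C)(C)Oc14 | intermediate
26 | (2E)-5-[(4S,5R)-4-hydroxy-2-(hydroxymethyl)-5-[(4-methoxy-2,2,6-trimethyl-1,3-benzodioxole-5-carbonyl)oxy]-4-methyl-3-oxocyclohex-1-en-1-yl]-4-oxopent-2-enoic acid | COc1c(C(=O)O[C@@H]2CC(CC(=O)/C=C/C(=O)O)=C(CO)C(=O)[C@@]2(C)O)c(C)cc4OC(C)(C)Oc14 | intermediate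
27 | (2E)-3-[(6R,7S)-7-hydroxy-6-[(4-methoxy-2,2,6-trimethyl-1,3-benzodioxole-5-carbonyl)oxy]-7-methyl-8-oxo-5,6,7,8-tetrahydro-1H-isochromen-3-yl]prop-2-enoic acid | COc1c(C(=O)O[C@@H]2CC3=C(COC(/C=C/C(=O)O)=C3)C(=O)[C@@]2(C)O)c(C)cc4OC(C)(C)Oc14 | intermediate
28 | (2E)-3-[(6R,7S)-6-(3,4-dihydroxy-2-methoxy-6-methylbenzoyl)oxy-7-hydroxy-7-methyl-8-oxo-5,6,7,8-tetrahydro-1H-isochromen-3-yl]prop-2-enoic acid | COc1c(O)c(O)cc(C)c1C(=O)O[C@@H]1CC2=C(COC(/C=C/C(=O)O)=C2)C(=O)[C@@]1(C)O | target

## Step count and risks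

Total step count: 14. Longest linear sequence: 9 steps (steps 1, 2, 4, 5, 6, 7, 12, 13, 14).

Steps most likely to fail:

1. Step 4. The aldol closure at the fully substituted, chlorine‑bearing carbon and the displacement at the resulting tertiary chloride may be slow, so that chloride is lost by elimination or Favorskii‑type contraction instead. The enal may also isomerise through its dienamine. Fallback: the route sets out again from 5, which is combined under the same amine catalysis with allyl 3-oxopentanoate F1 (from methyl 3‑oxopentanoate and allyl alcohol by transesterification). Acid‑promoted aldol condensation (TsOH, toluene) should then give the cyclohexenone allyl (1R,6R)-6-(furan-2-ylmethyl)-3-methyl-2-oxocyclohex-3-ene-1-carboxylate F2. Hydroxymethylation as in step 5 gives the hydroxymethyl ester F3 and silylation as in step 6 gives the silyl ether F4. Nucleophilic epoxidation of the enone (t‑BuOOH, DBU, CH2Cl2) anti to the furfuryl group, as is known for 5‑substituted 2‑methylcyclohexenones, returns to the route at 14.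

2. Step 7. β‑Hydride elimination may go toward C1 instead of C4a, the palladium enolate may be allylated at carbon, or zerovalent palladium may isomerise the epoxy ketone at 80 °C. Fallback: from 14, deallylation and decarboxylation at room temperature (Pd(PPh3)4, morpholine, THF) should give the ketone (1S,4R,6S)-3-({[tert-butyl(dimethyl)silyl]oxy}methyl)-4-(furan-2-ylmethyl)-1-methyl-7-oxabicyclo[4.1.0]heptan-2-one F5 as a mixture of epimers at the silyloxymethyl carbon. Dehydrogenation with 2‑iodoxybenzoic acid (DMSO, 65 °C) then returns to the route at 15.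

3. Step 12. The hindered carboxylate may open the oxirane too slowly, attack the tertiary carbon, or the medium may trigger vinylogous elimination by loss of a C5 proton. Fallback: from 15, acid‑catalysed hydrolysis (Sc(OTf)3 cat., THF/H2O, rt) with inversion at C6 should give the trans diol (5R,6S)-2-({[tert-butyl(dimethyl)silyl]oxy}methyl)-3-(furan-2-ylmethyl)-5,6-dihydroxy-6-methylcyclohex-2-en-1-one F6. Acid 20 is converted with oxalyl chloride and catalytic DMF into 4-methoxy-2,2,6-trimethyl-1,3-benzodioxole-5-carbonyl chloride F7. Acylation of the secondary hydroxyl of the diol with this chloride (Et3N, DMAP, CH2Cl2) returns to the route at 21.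

Further compounds
F1 | step 4 | allyl 3-oxopentanoate | CCC(=O)CC(=O)OCC=C
F2 | step 4 | allyl (1R,6R)-6-(furan-2-ylmethyl)-3-methyl-2-oxocyclohex-3-ene-1-carboxylate | C=CCOC(=O)[C@@H]1[C@@H](Cc2ccco2)CC=C(C)C1=O
F3 | step 4 | allyl (1R,6R)-6-(furan-2-ylmethyl)-1-(hydroxymethyl)-3-methyl-2-oxocyclohex-3-ene-1-carboxylate | C=CCOC(=O)[C@@]1(CO)[C@@H](Cc2ccco2)CC=C(C)C1=O
F4 | step 4 | allyl (1R,6R)-1-({[tert-butyl(dimethyl)silyl]oxy}methyl)-6-(furan-2-ylmethyl)-3-methyl-2-oxocyclohex-3-ene-1-carboxylate | C=CCOC(=O)[C@@]1(CO[Si](C)(C)C(C)(C)C)[C@@H](Cc2ccco2)CC=C(C)C1=O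
F5 | step 7 | (1S,4R,6S)-3-({[tert-butyl(dimethyl)silyl]oxy}methyl)-4-(furan-2-ylmethyl)-1-methyl-7-oxabicyclo[4.1.0]heptan-2-one | CC(C)(C)[Si](C)(C)OCC1[C@@H](Cc2ccco2)C[C@@H]3O[C@]3(C)C1=O
F6 | step 12 | (5R,6S)-2-({[tert-butyl(dimethyl)silyl]oxy}methyl)-3-(furan-2-ylmethyl)-5,6-dihydroxy-6-methylcyclohex-2-en-1-one | O[C@@H]1CC(Cc2ccco2)=C(CO[Si](C)(C)C(C)(C)C)C(=O)[C@@]1(C)O
F7 | step 12 | 4-methoxy-2,2,6-trimethyl-1,3-benzodioxole-5-carbonyl chloride | COc1c(C(Cl)=O)c(C)cc2OC(C)(C)Oc12
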